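**Retrosynthetic overview**
1. The target is a 6-alkylsalicylic acid. On the salicylate benzene ring, the carbon bearing CO2H (C1) lies between the carbon bearing the phenolic oxygen (C2) and the carbon bearing the 12-phenyldodecyl chain (C6). This contiguous O–C2 / C1 / C6 array makes the key step possible: C6 and C1 map onto the two carbons of an aryne triple bond, and the oxygen on C2 sits beside that triple bond.
2. Key disconnection: the aryl C6–CH2 bond and the C1–CO2H bond are broken in one operation, leading back to 3-methoxybenzyne (from 3-fluoroanisole), (12-phenyldodecyl)lithium and CO2.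
3. The chain comes from 12-bromododecan-1-ol and phenylmagnesium bromide (copper-catalysed sp2–sp3 coupling), followed by iodination and iodine–lithium exchange.
4. The last step is O-demethylation. No ring is formed in the route (both benzene rings are bought) and the target has no stereocentre.

Key step: step 3

**Step 1**
Reactants: 1 12-bromododecan-1-ol; 2 phenylmagnesium bromide
Product: 5 12-phenyldodecan-1-ol, via bromomagnesium 12-bromododecan-1-olate 3 (not isolated), via bromomagnesium 12-phenyldodecan-1-olate 4 (not isolated)
Conditions: 2 (2.5 equiv), Li2CuCl4 (3 mol %), THF, 0 °C → rt; then 1 M HCl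
Reagents that add atoms: none
Why: Copper-catalysed Kumada-type (Kochi) sp2–sp3 coupling, in which the first equivalent of 2 only deprotonates the hydroxyl group to give alkoxide 3 and the primary C–Br bond is then substituted by the phenylcopper species formed from Li2CuCl4 and further 2, primary bromides being the best substrates for this coupling.

**Step 2**
Reactants: 5 12-phenyldodecan-1-ol
Product: 7 (12-iodododecyl)benzene, via triphenyl(12-phenyldodecyloxy)phosphonium iodide 6 (not isolated)
Conditions: PPh3, I2, imidazole, CH2Cl2, 0 °C → rt
Reagents that add atoms: iodine, II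
Why: Appel-type iodination (Garegg–Samuelsson conditions), in which the primary alkoxyphosphonium ion 6 should undergo clean SN2 displacement by iodide, driven by formation of the P=O bond.

**Step 3**
Reactants: 7 (12-iodododecyl)benzene; 8 3-fluoroanisole (1-fluoro-3-methoxybenzene)
Product: 14 2-methoxy-6-(12-phenyldodecyl)benzoic acid, via (12-phenyldodecyl)lithium 9 (not isolated), via (2-fluoro-6-methoxyphenyl)lithium 10 (not isolated), via 3-methoxybenzyne 11 (not isolated), via [2-methoxy-6-(12-phenyldodecyl)phenyl]lithium 12 (not isolated), via lithium 2-methoxy-6-(12-phenyldodecyl)benzoate 13 (not isolated)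
Conditions: (a) 7 (1.1 equiv), t-BuLi (2.1 equiv per 7), Et2O/pentane, −78 °C → rt; (b) 8 (1.0 equiv), n-BuLi (1.0 equiv), THF, −78 °C; (c) cold solution b added slowly by cannula to solution a, −30 → 0 °C; (d) CO2 (g), −78 °C → rt; (e) 1 M HCl
Reagents that add atoms: carbon dioxide, O=C=O
Why: n-BuLi removes the proton of 8 that lies between fluorine and methoxy (directed ortho-metalation at the most acidic site), and on warming aryllithium 10 loses LiF to give 3-methoxybenzyne 11 in the presence of alkyllithium 9, made beforehand by iodine–lithium exchange of 7. Carbolithiation of the strained triple bond by 9 forms the aryl–CH2 bond and gives aryllithium 12, which CO2 carboxylates on the neighbouring carbon, so both carbon substituents enter in one flask. The closest known reaction type is the aryne three-component coupling, that is, organolithium addition to a 3-alkoxybenzyne followed by electrophilic trapping of the resulting ortho-alkoxyaryllithium. No ring is closed and no stereocentre is formed. The step needs regioselectivity, which the methoxy oxygen beside the triple bond secures: its inductive pull makes the aryne carbon meta to it the more electrophilic terminus and stabilises the negative charge developing in the in-plane orbital on the carbon ortho to it, aided by O–Li coordination, so the alkyl group ends up meta and lithium (then CO2H) ortho to OMe. It also needs chemoselectivity for 9 over aryllithiums 10 and 12 as nucleophiles, secured by adding cold 10 slowly to a slight excess of the far more nucleophilic, unhindered primary alkyllithium and by the absence of amine bases or free n-BuLi.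

**Step 4**
Reactants: 14 2-methoxy-6-(12-phenyldodecyl)benzoic acid
Product: 16 2-hydroxy-6-(12-phenyldodecyl)benzoic acid, via 2-bromo-5-(12-phenyldodecyl)-4H-1,3,2-benzodioxaborinin-4-one 15 (not isolated)
Conditions: BBr3 (3 equiv), CH2Cl2, −78 °C → rt; then H2O, 0 °C
Reagents that add atoms: none
Why: Lewis-acid cleavage of an aryl methyl ether, in which BBr3 is anchored by the neighbouring carboxyl group as chelate 15, bromide removes the O-methyl group by SN2 attack and hydrolysis releases the salicylic acid, while the saturated chain and the terminal phenyl ring are inert.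

**Compound list**
1 | 12-bromododecan-1-ol | OCCCCCCCCCCCCBr | starting material
2 | phenylmagnesium bromide | Br[Mg]c1ccccc1 | starting material
3 | bromomagnesium 12-bromododecan-1-olate | BrCCCCCCCCCCCCO[Mg]Br | intermediate
4 | bromomagnesium 12-phenyldodecan-1-olate | Br[Mg]OCCCCCCCCCCCCc1ccccc1 | intermediate
5 | 12-phenyldodecan-1-ol | OCCCCCCCCCCCCc1ccccc1 | intermediate
6 | triphenyl(12-phenyldodecyloxy)phosphonium iodide | [I-].c1ccccc1[P+](c1ccccc1)(c1ccccc1)OCCCCCCCCCCCCc1ccccc1 | intermediate
7 | (12-iodododecyl)benzene | ICCCCCCCCCCCCc1ccccc1 | intermediate
8 | 3-fluoroanisole (1-fluoro-3-methoxybenzene) | COc1cccc(F)c1 | starting material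
9 | (12-phenyldodecyl)lithium | [Li]CCCCCCCCCCCCc1ccccc1 | intermediate
10 | (2-fluoro-6-methoxyphenyl)lithium | COc1cccc(F)c1[Li] | intermediate
11 | 3-methoxybenzyne (1-methoxy-2,3-didehydrobenzene) | COC1=CC=CC#C1 | intermediate
12 | [2-methoxy-6-(12-phenyldodecyl)phenyl]lithium | COc1cccc(CCCCCCCCCCCCc2ccccc2)c1[Li] | intermediate
13 | lithium 2-methoxy-6-(12-phenyldodecyl)benzoate | COc1cccc(CCCCCCCCCCCCc2ccccc2)c1C(=O)[O-].[Li+] | intermediate
14 | 2-methoxy-6-(12-phenyldodecyl)benzoic acid | COc1cccc(CCCCCCCCCCCCc2ccccc2)c1C(=O)O | intermediate
15 | 2-bromo-5-(12-phenyldodecyl)-4H-1,3,2-benzodioxaborinin-4-one | O=C1OB(Br)Oc2cccc(CCCCCCCCCCCCc3ccccc3)c12 | intermediate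
16 | 2-hydroxy-6-(12-phenyldodecyl)benzoic acid | O=C(O)c1c(O)cccc1CCCCCCCCCCCCc1ccccc1 | target

**Totals**
Total step count: 4. Longest linear sequence: 4 steps (1 → 5 → 7 → 14 → 16).

**Steps most likely to fail**

Step 3. The aryne may be intercepted by aryllithium 10 or 12 instead of alkyllithium 9, giving biaryls. Aryllithium 12 may also be protonated by the medium before carboxylation. Fallback (sets out from 7, comes back at 14): cross-coupling replaces the aryne. Zinc insertion into 7 (Zn dust activated with 1,2-dibromoethane and Me3SiCl, LiCl, THF, 40 °C) should give (12-phenyldodecyl)zinc iodide F1. Negishi coupling of F1 with commercial methyl 2-bromo-6-methoxybenzoate (COC(=O)c1c(Br)cccc1OC) under Pd(OAc)2/SPhos in THF at 50 °C should give methyl 2-methoxy-6-(12-phenyldodecyl)benzoate F2. Hydrolysis of the hindered ester with KOH in DMSO/H2O at 100 °C should give potassium 2-methoxy-6-(12-phenyldodecyl)benzoate F3, and acidification with HCl should give 14.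

Step 1. The poorly soluble alkoxide 3 may couple slowly, so that the Grignard reagent is consumed by homocoupling and the alkyl bromide by reduction or elimination. Fallback (sets out from 1, comes back at 5): a nickel-catalysed reductive cross-electrophile coupling of 1 with bromobenzene (Brc1ccccc1), using NiI2 hydrate, 1,10-phenanthroline, pyridine, NaI and Zn dust in DMPU at 60 °C. It joins two electrophiles, needs no basic organometallic reagent, and should tolerate the free hydroxyl group and give 5 directly. No new compound is made on the way.

Step 4. Ether cleavage may stop short, or the electron-rich salicylic acid may undergo acid-promoted protodecarboxylation during Lewis-acid treatment and work-up. Fallback (sets out from 14, comes back at 16): nucleophilic instead of electrophilic dealkylation. Heating 14 with NaSEt in DMF at 130 °C should remove the O-methyl group by SN2 attack of thiolate and give disodium 2-oxido-6-(12-phenyldodecyl)benzoate F4, which cold dilute HCl should convert into 16.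

**Further compounds**
F1 | step 3 | (12-phenyldodecyl)zinc iodide | I[Zn]CCCCCCCCCCCCc1ccccc1
F2 | step 3 | methyl 2-methoxy-6-(12-phenyldodecyl)benzoate | COC(=O)c1c(OC)cccc1CCCCCCCCCCCCc1ccccc1
F3 | step 3 | potassium 2-methoxy-6-(12-phenyldodecyl)benzoate | COc1cccc(CCCCCCCCCCCCc2ccccc2)c1C(=O)[O-].[K+]
F0 | step 1 | none | none
F4 | step 4 | disodium 2-oxido-6-(12-phenyldodecyl)benzoate | [Na+].[Na+].[O-]C(=O)c1c([O-])cccc1CCCCCCCCCCCCc1ccccc1
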